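The pitfall in a nearly finished flask is to watch what is made: the target column of the oak run stays flat within its scatter of 1 percentage point, so it says little about stopping, and the question goes to the fraction left instead.

| flask | starting material | reagent | remark | time |
|---|---|---|---|---|
| elm | 0.090 M | 0.072 M | run made earlier |  |
| oak | 0.090 M | 0.16 M | run made earlier |  |
| alder | 0.045 M | 0.108 M | run made earlier |  |
| flask | 0.090 M | 0.108 M |  | 25 min |

| run | time / min | starting material / % | target / % |
|---|---|---|---|
| elm | 5.00 | 24.6 | 41.2 |
| elm | 10.0 | 20.8 | 46.1 |
| elm | 15.0 | 20.2 | 45.3 |
| elm | 20.0 | 20.1 | 45.1 |
| elm | 25.0 | 21.7 | 45.6 |
| oak | 5.00 | 1.0 | 57.1 |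
| oak | 10.0 | 0 | 57.9 |
| oak | 15.0 | 0 | 56.5 |
| oak | 20.0 | 0 | 58.0 |
| oak | 25.0 | 1.0 | 58.9 |
| alder | 5.00 | 2.1 | 55.1 |
| alder | 10.0 | 0 | 59.1 |
| alder | 15.0 | 0 | 60.0 |
| alder | 20.0 | 0 | 59.3 |
| alder | 25.0 | 2.4 | 56.5 |

(scatter of a reading: 1 percentage point)

- steps under discussion: adduct -> target; starting material + reagent <-> adduct; target <-> isomer of the product
- the reaction counts as stopped when no species that holds the starting material changes by six tenths of a point or more over the second half of the time

- at 25 min, what has stopped the reaction, if anything has (forward and back rates have come level / all of the starting material has reacted / the reagent has run out first / it is still moving)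
- how much of the starting material has reacted by 25 min
- how much target there is at 25 min, in percent of the starting material charged

The elm run levels off with starting material reading near 20.1%, and one reagent per starting material predicts 20.0%, so the two are read as reacting one to one. In the oak and alder runs, with starting material reading 0% at 20.0 min, target reads 58.0% and 59.3%, so in these readings about 58.6% of what reacted stands as target. The flask has 0.0180 M more reagent than starting material, which makes starting material its limiting reagent.

For a one-to-one pair taken up by a single second-order step, ln(c plentiful / c scarce) climbs straight with time, and the runs are read here as if that held. Call its slope per unit of gap the climb constant k, an apparent second-order constant. The first oak reading gives k = 10.8 /M/min, which reckons starting material in the flask at 1.57% at half time. That link is weak, since the reading of 1.0% equals its scatter.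

The first elm reading stands 4.6 points above its level, and the elm gap equals the flask's. It gives k = 16.2 /M/min. The reckoning then puts starting material in the flask at 0.450% at half time and 0.0116% at 25 min. The reckoned fall of 0.44 points lies narrowly under the stopping mark, so the reckoning commits to starting material used up, down to 0.0116%, with target near 58.6%.

The forecast differs on the end: it is still moving, with conversion 99.8% and target 57.5%, for “the fall over the second half is about 1 point, above the 0.6 threshold”.

The flask's answer on the end is: all of the starting material has reacted, with conversion >99.9% and target 58.5%.

    adduct → target (k = 0.0120 /s)
    starting material + reagent ⇌ adduct (K = 66.0 /M, k = 0.860 /M/s)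
    target ⇌ isomer of the product (K = 0.710, k = 0.0120 /s)

At 2.50 min the flask held starting material 13.2% and adduct 20.2% beside target 43.6% and isomer of the product 23.0%, the steps to adduct, to target and to isomer of the product running side by side. By 12.5 min the flask's starting material stood at 0.517% and adduct at 0.420%, against the reckoned 0.450% of starting material, and the fall of starting material from there to 25 min was 0.51 points.

In the neighbour flask with 0.065 M reagent, reagent is the scarce partner across a gap of 0.0250 M. There k reckons 0.00115% of the reagent left at 25 min, with starting material at 27.8% and target at 42.4%. The computed neighbour holds reagent 0%, starting material 28% and target 42.2%.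

(Readings and results come from a simulation with constants of no real substance.)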